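**Strategy.** Everything rests on cutting the bond between cyclohexene C6 and the exocyclic carbinol carbon. The carbinol carbon, C6, the coumarin-bearing C1–H and the C2=C3 alkene of the cyclohexene ring form a bishomoallylic (4-penten-1-ol) array. This is the retron of a nickel-catalysed reductive homoallylation of an aldehyde by a 1,3-diene. The key step therefore couples 8-formyl-5,7-dimethoxycoumarin with a flat, achiral 2-(coumarin-8-yl)cyclohexa-1,3-diene made from isophorone. In one operation it forms the C6–carbinol bond, delivers the C1 hydrogen, leaves the alkene at C2=C3 and sets all three stereocentres under catalyst control.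

Key step: step 5

Remark (numbering): in the text the cyclohexene of the target is numbered C1 (bears a coumarin), C2=C3(CH3), C4H2, C5(CH3)2, C6 (bears the carbinol arm).
Assumption 1: electrophilic substitution of 5,7-dimethoxycoumarin (iodination, formylation) is taken to occur at C8, para to the 5-OMe and ortho to the 7-OMe, and not at C6 or C3.
Assumption 2: the antipode of the chiral phosphoramidite that leads to the (1S,6R,R) series cannot be predicted and is to be assigned in an initial screen.

Step 1
Reactants: 1 isophorone (3,5,5-trimethylcyclohex-2-en-1-one)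
Product: 3 dienyl triflate (3,3,5-trimethylcyclohexa-1,5-dien-1-yl trifluoromethanesulfonate), via lithium dienolate 2 (not isolated)
Conditions: LDA (1.1 equiv), THF, −78 °C; then PhNTf2, −78 °C → rt; aqueous work-up
Reagents that add atoms: N-phenylbis(trifluoromethanesulfonimide), O=S(=O)(N(c1ccccc1)S(=O)(=O)C(F)(F)F)C(F)(F)F
Why: Kinetic deprotonation of the enone at the α′-methylene should give the cross-conjugated dienolate 2, and its O-sulfonylation gives the dienyl triflate (enol triflate formation); no stereocentre is formed.

Step 2
Reactants: 4 5,7-dimethoxycoumarin (5,7-dimethoxy-2H-chromen-2-one)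
Product: 5 8-iodo-5,7-dimethoxy-2H-chromen-2-one
Conditions: NIS (1.05 equiv), TFA (cat.), MeCN, 0 °C → rt, dark
Reagents that add atoms: N-iodosuccinimide, O=C1CCC(=O)N1I
Why: Electrophilic aromatic iodination with acid-activated NIS should take place at C8, the arene position para to the 5-OMe and ortho to the 7-OMe, while the electron-poor lactone alkene stays untouched.

Step 3
Reactants: 3 dienyl triflate; 5 8-iodo-5,7-dimethoxy-2H-chromen-2-one
Product: 7 5,7-dimethoxy-8-(3,3,5-trimethylcyclohexa-1,5-dien-1-yl)-2H-chromen-2-one (achiral 2-aryl-1,3-diene; coumarin C8 on the central diene carbon), via dienyl pinacol boronate 6 (not isolated)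
Conditions: B2pin2, PdCl2(dppf) (5 mol %), KOAc, dioxane, 80 °C; then 5, SPhos Pd G3 (3 mol %), aq K3PO4, 70 °C; work-up at pH 4–5
Reagents that add atoms: none
Why: One-pot Miyaura borylation of the alkenyl triflate followed by Suzuki–Miyaura coupling with the di-ortho-substituted aryl iodide (SPhos-type catalyst) should give the diene, which cannot aromatise because of the gem-dimethyl group; no stereocentre is formed.

Step 4
Reactants: 4 5,7-dimethoxycoumarin
Product: 9 5,7-dimethoxy-2-oxo-2H-chromene-8-carbaldehyde, via α-chloro methyl ether 8 (not isolated)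
Conditions: Cl2CHOMe, TiCl4, CH2Cl2, 0 °C → rt; then H2O
Reagents that add atoms: dichloromethyl methyl ether, COC(Cl)Cl; water, O
Why: Rieche formylation, in which TiCl4-activated dichloromethyl methyl ether substitutes the most nucleophilic arene position C8 and the α-chloro ether 8 is hydrolysed to the aldehyde on aqueous work-up.

Step 5
Reactants: 7 5,7-dimethoxy-8-(3,3,5-trimethylcyclohexa-1,5-dien-1-yl)-2H-chromen-2-one; 9 5,7-dimethoxy-2-oxo-2H-chromene-8-carbaldehyde
Product: 11 8-[(1S,6R)-6-[(R)-(5,7-dimethoxy-2-oxo-2H-chromen-8-yl)(hydroxy)methyl]-3,5,5-trimethylcyclohex-2-en-1-yl]-5,7-dimethoxy-2H-chromen-2-one (IN0553), via ethylzinc alkoxide 10 (not isolated)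
Conditions: Ni(acac)2 (10 mol %), chiral spiro phosphoramidite (SIPHOS type, 12 mol %), Et2Zn (3 equiv), toluene, 0 °C → rt; aq NH4Cl
Reagents that add atoms: none
Why: Ligated Ni(0) should bind the s-cis diene of 7 η4 and undergo oxidative cyclisation with the aldehyde of 9, forming the bond between the diene CH next to CMe2 (future C6) and the carbonyl carbon on the nickel-bound face; Zn-to-Ni ethyl transfer, β-hydride elimination (ethylene) and C–H reductive elimination then place hydrogen on the aryl-bearing allyl terminus (future C1) from the same face and leave the C2=C3 alkene. The closest known reaction type is the nickel-catalysed reductive homoallylation of aldehydes with 1,3-dienes (Et3B or Et2Zn as reductant, spiro phosphoramidites in the asymmetric variant); no ring of the product is closed, the five-membered oxanickelacycle being transient. C1 is set by this syn hydride delivery, which puts H-1 cis to the new carbinol arm and hence the two large substituents trans. The carbinol centre is set in the oxidative cyclisation, where the carbonyl oxygen points to nickel and the coumarin points away from the diene; because ring carbon C5 sits in the inside (Z) position of the reacting terminus this gives the syn C6/carbinol relationship, as a Z-crotyl unit does in a closed transition state, and the absolute sense of all three centres follows from the diene face chosen by the ligand. The step needs regioselection for the CH terminus over the methyl-bearing terminus, which the fully substituted nature of the latter and the adjacent 2-aryl group (as in isoprene) should secure, and chemoselection over the coumarin enoates and over direct ethyl transfer, which the stronger Ni(0) affinity of the diene/aldehyde pair and the low electrophilicity of the donor-substituted coumarin C4 should secure.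

**Compound list**
1 | isophorone (3,5,5-trimethylcyclohex-2-en-1-one) | CC1=CC(=O)CC(C)(C)C1 | starting material
2 | lithium 3,3,5-trimethylcyclohexa-1,5-dien-1-olate (kinetic cross-conjugated dienolate) | [Li]OC1=CC(C)(C)CC(C)=C1 | intermediate
3 | 3,3,5-trimethylcyclohexa-1,5-dien-1-yl trifluoromethanesulfonate | CC1=CC(OS(=O)(=O)C(F)(F)F)=CC(C)(C)C1 | intermediate
4 | 5,7-dimethoxycoumarin (5,7-dimethoxy-2H-chromen-2-one) | COc1cc(OC)c2ccc(=O)oc2c1 | starting material
5 | 8-iodo-5,7-dimethoxy-2H-chromen-2-one | COc1cc(OC)c2ccc(=O)oc2c1I | intermediate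
6 | 4,4,5,5-tetramethyl-2-(3,3,5-trimethylcyclohexa-1,5-dien-1-yl)-1,3,2-dioxaborolane | CC1=CC(B2OC(C)(C)C(C)(C)O2)=CC(C)(C)C1 | intermediate
7 | 5,7-dimethoxy-8-(3,3,5-trimethylcyclohexa-1,5-dien-1-yl)-2H-chromen-2-one | COc1cc(OC)c2ccc(=O)oc2c1C1=CC(C)(C)CC(C)=C1 | intermediate
8 | 8-[chloro(methoxy)methyl]-5,7-dimethoxy-2H-chromen-2-one | COC(Cl)c1c(OC)cc(OC)c2ccc(=O)oc12 | intermediate
9 | 5,7-dimethoxy-2-oxo-2H-chromene-8-carbaldehyde | COc1cc(OC)c2ccc(=O)oc2c1C=O | intermediate
10 | ethylzinc alkoxide of 11 (O–ZnEt in place of O–H, same configuration) | COc1cc(OC)c2ccc(=O)oc2c1[C@H]1C=C(C)CC(C)(C)[C@@H]1[C@@H](O[Zn]CC)c1c(OC)cc(OC)c2ccc(=O)oc12 | intermediate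
11 | 8-[(1S,6R)-6-[(R)-(5,7-dimethoxy-2-oxo-2H-chromen-8-yl)(hydroxy)methyl]-3,5,5-trimethylcyclohex-2-en-1-yl]-5,7-dimethoxy-2H-chromen-2-one (IN0553) | COc1cc(OC)c2ccc(=O)oc2c1[C@H]1C=C(C)CC(C)(C)[C@@H]1[C@@H](O)c1c(OC)cc(OC)c2ccc(=O)oc12 | target

**Step count.** Total: 5 steps. Longest linear sequence: 3 steps (1 → 3 → 7 → 11, steps 1, 3 and 5).

**Steps most likely to fail**

1. Step 5. The oxidative cyclisation may stall at the neopentyl-type diene terminus with a bulky chiral ligand and a di-ortho-substituted aldehyde. The ligand may also discriminate the two diene faces poorly, or ethyl transfer to the aldehyde may compete. Fallback, setting out from 7 and 9: the ligand-free racemic homoallylation protocol (Ni(acac)2, Et3B, THF, rt) should still be governed by the same substrate-based relative stereocontrol and give the racemate. This consists of 11 and its mirror image, the (1R,6S,S)-enantiomer of 11 F1. Preparative chromatography on a chiral stationary phase (SFC or HPLC) then separates the two and the route is rejoined at 11.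

2. Step 3. The dienyl boronate may protodeboronate or dimerise before it couples. Transmetalation onto the hindered aryl–palladium species may be slow, and the aqueous base may open the lactone. Fallback, setting out from 5 and 3: LiCl-promoted zinc insertion into the aryl iodide (Zn dust, LiCl, THF, 25–50 °C) gives (5,7-dimethoxy-2-oxo-2H-chromen-8-yl)zinc iodide F2. A base-free, anhydrous Negishi coupling of F2 with triflate 3 (Pd(OAc)2/SPhos, THF, 50 °C) rejoins the route at 7.

3. Step 2. Iodination may partly take place at C6 or at the C3=C4 alkene, or run on to a diiodide, so that the pure 8-iodide is hard to obtain. Fallback, setting out from 9: Baeyer–Villiger (Dakin-type) oxidation of the electron-rich aldehyde (mCPBA, CH2Cl2) gives 5,7-dimethoxy-2-oxo-2H-chromen-8-yl formate F3. Mild methanolysis (KHCO3, MeOH) gives 8-hydroxy-5,7-dimethoxy-2H-chromen-2-one F4, and Tf2O/pyridine gives 5,7-dimethoxy-2-oxo-2H-chromen-8-yl trifluoromethanesulfonate F5. F5 takes the place of 5 in the borylation/Suzuki sequence of step 3 and the route is rejoined at 7.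

**Further compounds**
F1 | step 5 | 8-[(1R,6S)-6-[(S)-(5,7-dimethoxy-2-oxo-2H-chromen-8-yl)(hydroxy)methyl]-3,5,5-trimethylcyclohex-2-en-1-yl]-5,7-dimethoxy-2H-chromen-2-one (enantiomer of 11) | COc1cc(OC)c2ccc(=O)oc2c1[C@@H]1C=C(C)CC(C)(C)[C@H]1[C@H](O)c1c(OC)cc(OC)c2ccc(=O)oc12
F2 | step 3 | (5,7-dimethoxy-2-oxo-2H-chromen-8-yl)zinc iodide | COc1cc(OC)c2ccc(=O)oc2c1[Zn]I
F3 | step 2 | 5,7-dimethoxy-2-oxo-2H-chromen-8-yl formate | COc1cc(OC)c2ccc(=O)oc2c1OC=O
F4 | step 2 | 8-hydroxy-5,7-dimethoxy-2H-chromen-2-one | COc1cc(OC)c2ccc(=O)oc2c1O
F5 | step 2 | 5,7-dimethoxy-2-oxo-2H-chromen-8-yl trifluoromethanesulfonate | COc1cc(OC)c2ccc(=O)oc2c1OS(=O)(=O)C(F)(F)F
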